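The depside is cut at its aryl ester into commercial methyl 2,4-dihydroxy-3,6-dimethylbenzoate (ring A) and a ring B acid. The feature exploited is the vicinal C6 methyl/C5 chlorine pair of ring B, flanked by the C1 carboxyl carbon and the C4 oxygen. With C1 masked as a 4,4-dimethyloxazoline and both oxygens as methyl ethers, a C5–C6 aryne takes up methyl at C6 and chlorine at C5 in one flask. The precursor is the pentasubstituted 5-chloro-2,4-dimethoxy-3-methylphenyl oxazoline, whose chlorine is the leaving group and whose only ring hydrogen is at C6. The hindered oxazoline is then unmasked by reduction–oxidation, not hydrolysis, and the methyl ethers are removed last.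

Key step: step 3

Remark on numbering: ring B positions are counted C1 (carboxyl-level carbon), C2 (O), C3 (CH3), C4 (O), C5 (Cl), C6 (CH3) in every intermediate, whatever the locants of the systematic name; ring A is the methyl benzoate ring.

Step 1
Reactants: 1 2,4-dimethoxy-3-methylbenzaldehyde
Product: 2 5-chloro-2,4-dimethoxy-3-methylbenzaldehyde
Conditions: SO2Cl2 (1.05 equiv), CH2Cl2, 0 °C to rt
Reagents that add atoms: sulfuryl chloride O=S(=O)(Cl)Cl
Why: Electrophilic aromatic chlorination should occur only at C5, which is ortho to the C4 methoxy and para to the C2 methoxy, whereas C6 is meta to both ethers and ortho to the deactivating formyl group.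

Step 2
Reactants: 2 5-chloro-2,4-dimethoxy-3-methylbenzaldehyde; 3 2-amino-2-methylpropan-1-ol
Product: 5 2-(5-chloro-2,4-dimethoxy-3-methylphenyl)-4,4-dimethyl-4,5-dihydro-1,3-oxazole, via oxazolidine 4 (not isolated)
Conditions: t-BuOH, rt; then I2, K2CO3, 70 °C
Reagents that add atoms: none
Why: Condensation gives the N,O-acetal 4, and its iodine-mediated oxidative dehydrogenation under carbonate buffering is an established one-flask conversion of aryl aldehydes into 2-aryl oxazolines, the ring being safe from halogenation because C5 is already blocked.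

Step 3
Reactants: 5 2-(5-chloro-2,4-dimethoxy-3-methylphenyl)-4,4-dimethyl-4,5-dihydro-1,3-oxazole; 6 methyllithium; 7 hexachloroethane
Product: 11 2-(3-chloro-4,6-dimethoxy-2,5-dimethylphenyl)-4,4-dimethyl-4,5-dihydro-1,3-oxazole, via C6 aryllithium 8 (not isolated), via C5–C6 aryne 9 (not isolated), via C5 aryllithium 10 (not isolated)
Conditions: MeLi (3.5 equiv), THF, −78 °C then −20 °C; C2Cl6 (4 equiv), −78 °C to rt
Reagents that add atoms: methyllithium [Li]C; hexachloroethane ClC(Cl)(Cl)C(Cl)(Cl)Cl
Why: Methyllithium bound to the oxazoline nitrogen removes the single ring hydrogen at C6, which is acidified by the oxazoline and by the neighbouring chlorine, and on warming aryllithium 8 loses LiCl to give the C5–C6 aryne 9. A second methyllithium, again delivered from the nitrogen, adds its carbon to C6 and leaves the carbanion at C5 (10), to which hexachloroethane transfers chlorine with loss of tetrachloroethene. The closest known reaction type is oxazoline-directed aryne generation from meta-chloroaryl oxazolines with tandem organolithium addition and electrophilic trapping of the resulting aryllithium. No ring is closed and no stereocentre is formed. The step needs methyl at C6 and the anion at C5, which is secured twice: by nitrogen-directed delivery to the ortho carbon and by the C4 methoxy, which, as in 3-methoxybenzyne, places the negative charge on the carbon next to oxygen. It also needs the C2 methoxy to escape ipso substitution by methyllithium, which is secured by completing the C6 metalation at −78 °C so that the ring is anionic before warming, and later by the two ortho substituents that twist the oxazoline out of conjugation.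

Step 4
Reactants: 11 2-(3-chloro-4,6-dimethoxy-2,5-dimethylphenyl)-4,4-dimethyl-4,5-dihydro-1,3-oxazole
Product: 14 3-chloro-4,6-dimethoxy-2,5-dimethylbenzaldehyde, via N-methyloxazolinium triflate 12 (not isolated), via N-methyloxazolidine 13 (not isolated)
Conditions: MeOTf, CH2Cl2, rt; NaBH4, MeOH/THF, 0 °C; aq. oxalic acid, THF, rt
Reagents that add atoms: water O
Why: Because a doubly ortho-substituted aryl oxazoline resists direct hydrolysis, it is unmasked by the standard sequence of N-methylation, hydride reduction at C2 and mild acid hydrolysis of the resulting N,O-acetal, none of which should affect the aryl chloride or the methyl ethers.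

Step 5
Reactants: 14 3-chloro-4,6-dimethoxy-2,5-dimethylbenzaldehyde
Product: 15 3-chloro-4,6-dimethoxy-2,5-dimethylbenzoic acid
Conditions: NaClO2, NaH2PO4, 2-methylbut-2-ene, t-BuOH/H2O, rt
Reagents that add atoms: sodium chlorite [Na+].[O-]Cl=O
Why: Pinnick oxidation converts hindered aryl aldehydes into acids under buffered conditions, and the fully substituted ring offers no position to the hypochlorous acid that the alkene scavenges.

Step 6
Reactants: 15 3-chloro-4,6-dimethoxy-2,5-dimethylbenzoic acid; 16 methyl 2,4-dihydroxy-3,6-dimethylbenzoate
Product: 18 methyl 4-[(3-chloro-4,6-dimethoxy-2,5-dimethylbenzoyl)oxy]-2-hydroxy-3,6-dimethylbenzoate, via mixed trifluoroacetic anhydride 17 (not isolated)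
Conditions: (CF3CO)2O, toluene, rt
Reagents that add atoms: none
Why: Mixed-anhydride esterification with trifluoroacetic anhydride suits a doubly ortho-substituted, electron-rich acid because 17 ionises readily towards the acylium ion, and it should acylate the free C4 hydroxyl of 16 in preference to the C2 hydroxyl that is hydrogen-bonded to the ester carbonyl.

Step 7
Reactants: 18 methyl 4-[(3-chloro-4,6-dimethoxy-2,5-dimethylbenzoyl)oxy]-2-hydroxy-3,6-dimethylbenzoate
Product: 19 methyl 4-[(3-chloro-4,6-dihydroxy-2,5-dimethylbenzoyl)oxy]-2-hydroxy-3,6-dimethylbenzoate (CNP0106652.0)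
Conditions: BBr3 (5 equiv), CH2Cl2, −78 to 0 °C; then H2O
Reagents that add atoms: none
Why: Lewis acid ether cleavage with BBr3 removes both ring B methyl ethers by bromide attack at the O-methyl carbon, the C2 ether being activated by chelation to the ester carbonyl and the C4 ether by its twisted, doubly flanked position, while the aryl ester has no alkyl–oxygen bond to break and the methyl ester should survive at low temperature.

Compound list
1 | 2,4-dimethoxy-3-methylbenzaldehyde | COc1ccc(C=O)c(OC)c1C | starting material
2 | 5-chloro-2,4-dimethoxy-3-methylbenzaldehyde | COc1c(C)c(OC)c(Cl)cc1C=O | intermediate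
3 | 2-amino-2-methylpropan-1-ol | CC(C)(N)CO | starting material
4 | 2-(5-chloro-2,4-dimethoxy-3-methylphenyl)-4,4-dimethyl-1,3-oxazolidine (racemic at C2, in equilibrium with its open imine) | COc1c(C)c(OC)c(Cl)cc1C1NC(C)(C)CO1 | intermediate
5 | 2-(5-chloro-2,4-dimethoxy-3-methylphenyl)-4,4-dimethyl-4,5-dihydro-1,3-oxazole | COc1c(C)c(OC)c(Cl)cc1C1=NC(C)(C)CO1 | intermediate
6 | methyllithium | [Li]C | starting material
7 | hexachloroethane | ClC(Cl)(Cl)C(Cl)(Cl)Cl | starting material
8 | [2-chloro-6-(4,4-dimethyl-4,5-dihydro-1,3-oxazol-2-yl)-3,5-dimethoxy-4-methylphenyl]lithium (5 lithiated at ring B C6) | COc1c(C)c(OC)c(Cl)c([Li])c1C1=NC(C)(C)CO1 | intermediate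
9 | 2-(2,4-dimethoxy-3-methyl-5,6-didehydrophenyl)-4,4-dimethyl-4,5-dihydro-1,3-oxazole (aryne, formal triple bond between ring B C5 and C6) | COC1=C(C2=NC(C)(C)CO2)C#CC(OC)=C1C | intermediate
10 | [3-(4,4-dimethyl-4,5-dihydro-1,3-oxazol-2-yl)-4,6-dimethoxy-2,5-dimethylphenyl]lithium (lithium at ring B C5) | COc1c(C)c(OC)c([Li])c(C)c1C1=NC(C)(C)CO1 | intermediate
11 | 2-(3-chloro-4,6-dimethoxy-2,5-dimethylphenyl)-4,4-dimethyl-4,5-dihydro-1,3-oxazole | COc1c(C)c(OC)c(Cl)c(C)c1C1=NC(C)(C)CO1 | intermediate
12 | 2-(3-chloro-4,6-dimethoxy-2,5-dimethylphenyl)-3,4,4-trimethyl-4,5-dihydro-1,3-oxazol-3-ium trifluoromethanesulfonate | COc1c(C)c(OC)c(Cl)c(C)c1C1=[N+](C)C(C)(C)CO1.[O-]S(=O)(=O)C(F)(F)F | intermediate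
13 | 2-(3-chloro-4,6-dimethoxy-2,5-dimethylphenyl)-3,4,4-trimethyl-1,3-oxazolidine (racemic at C2) | COc1c(C)c(OC)c(Cl)c(C)c1C1N(C)C(C)(C)CO1 | intermediate
14 | 3-chloro-4,6-dimethoxy-2,5-dimethylbenzaldehyde | COc1c(C)c(OC)c(Cl)c(C)c1C=O | intermediate
15 | 3-chloro-4,6-dimethoxy-2,5-dimethylbenzoic acid | COc1c(C)c(OC)c(Cl)c(C)c1C(=O)O | intermediate
16 | methyl 2,4-dihydroxy-3,6-dimethylbenzoate | COC(=O)c1c(C)cc(O)c(C)c1O | starting material
17 | 3-chloro-4,6-dimethoxy-2,5-dimethylbenzoic trifluoroacetic anhydride | COc1c(C)c(OC)c(Cl)c(C)c1C(=O)OC(=O)C(F)(F)F | intermediate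
18 | methyl 4-[(3-chloro-4,6-dimethoxy-2,5-dimethylbenzoyl)oxy]-2-hydroxy-3,6-dimethylbenzoate | COC(=O)c1c(C)cc(OC(=O)c2c(C)c(Cl)c(OC)c(C)c2OC)c(C)c1O | intermediate
19 | methyl 4-[(3-chloro-4,6-dihydroxy-2,5-dimethylbenzoyl)oxy]-2-hydroxy-3,6-dimethylbenzoate | COC(=O)c1c(C)cc(OC(=O)c2c(C)c(Cl)c(O)c(C)c2O)c(C)c1O | target

Total step count: 7. Longest linear sequence: 7 steps (1 to 19); compounds 3, 6, 7 and 16 are commercial and enter directly.

Steps most likely to fail

Step 3. Three processes threaten it: ipso substitution of the C2 methoxy by methyllithium before C6 metalation is complete, interception of the aryne by another aryllithium, and proton transfer that quenches the C5 carbanion before chlorine transfer. The fallback avoids the aryne altogether. Compound 5 is deprotonated at C6 with lithium 2,2,6,6-tetramethylpiperidide (LiTMP) in THF at −78 °C, a base too hindered to attack the methoxy-bearing carbon, which gives the same aryllithium 8. Held at −78 °C, below the temperature at which LiCl is lost, 8 is methylated with iodomethane (directed ortho-metalation and alkylation), so the original chlorine stays at C5. The fallback sets out from 5 and comes back to the route at 11; new compounds: none (F0).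

Step 7. The Lewis acid may cleave one of the two ester linkages, or the hindered C4 ether may be cleaved incompletely. The fallback reverses the order of ether cleavage and esterification. It sets out from 15, which is demethylated with BBr3 (CH2Cl2, −78 °C to rt) to 3-chloro-4,6-dihydroxy-2,5-dimethylbenzoic acid F1. This acid is activated with trifluoroacetic anhydride in toluene, in the presence of an excess of 16, as 3-chloro-4,6-dihydroxy-2,5-dimethylbenzoic trifluoroacetic anhydride F2. The C4 hydroxyl of F1, flanked by methyl and chlorine and less nucleophilic, should compete poorly with the C4 hydroxyl of 16, and a NaHCO3/methanol work-up should remove any aryl trifluoroacetates. The fallback comes back to the route at 19.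

Step 6. Acylation by the doubly ortho-substituted acyl donor may be slow, and the acylium ion may attack the free C5 carbon of ring A (C-acylation) instead of oxygen. The fallback moves the esterification to basic conditions with a preformed acyl chloride. It sets out from 15, which oxalyl chloride and catalytic DMF in CH2Cl2 convert into 3-chloro-4,6-dimethoxy-2,5-dimethylbenzoyl chloride F3. This is added to 16 and K2CO3 in acetone, where the more acidic, non-chelated C4 phenoxide of 16 is acylated and only O-acylation is possible. The fallback comes back to the route at 18.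

Further compounds
F0 | step 3 | none | none
F1 | step 7 | 3-chloro-4,6-dihydroxy-2,5-dimethylbenzoic acid | Cc1c(Cl)c(O)c(C)c(O)c1C(=O)O
F2 | step 7 | 3-chloro-4,6-dihydroxy-2,5-dimethylbenzoic trifluoroacetic anhydride | Cc1c(Cl)c(O)c(C)c(O)c1C(=O)OC(=O)C(F)(F)F
F3 | step 6 | 3-chloro-4,6-dimethoxy-2,5-dimethylbenzoyl chloride | COc1c(C)c(OC)c(Cl)c(C)c1C(Cl)=O
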